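## Plan

- Core numbering (bicyclo[3.1.0]hexane): C1 = fusion C–CH3, C2 = C(Ar)(CH3), C3–C4 = CH2CH2, C5 = fusion CH, C6 = cyclopropane CH2. The retrosynthesis first cuts the two Ar–Br bonds, masks O–H as O–CH3, and desaturates C3–C4.
- C1–C5 and C5–C6 are then cut together. This unfolds both rings into the acyclic 1,5-enyne 11, H2C6=C1(CH3)–C2(Ar)(CH3)–C3H2–C4≡C5H.
- Enabling feature: the cyclopropane shares its C1–C5 edge with a cyclopentane whose C3–C4 edge is unsubstituted, and C5 and C6 carry only hydrogen. This is the retron of a 1,5-enyne cycloisomerisation, with C6=C1 as the alkene, C4≡C5 as the alkyne and a C3–H as the migrating hydride.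
- Enyne 11 is cut at C1=C6 (Wittig), C1–CH3 (MeLi on the acid), C2–C3 (propargylation) and C2–Ar (α-arylation), leading back to 1, 2 and 5.
- Forward: steps 1–6 build the chain around C2 and step 7 forms both carbocycles at once. Alkene reduction, O-demethylation and double bromination follow.
- Stereochemistry: C2 comes from an enediolate alkylation controlled by a chiral lithium amide (step 3). C1 and C5 are relayed from C2 in step 7 by allylic strain, and the cis fusion is geometric.

Key step: step 7

Assumption: the (R,R)-tetraamine of step 3 is taken to expose the same enediolate face as with simple arylacetic acids, which corresponds to (S)-7. If the sense proves opposite, the (S,S)-antipode is used with no other change.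

## Route

Step 1
Reactants: 1 2-bromo-5-methylanisole; 2 tert-butyl propionate
Product: 3 tert-butyl 2-(2-methoxy-4-methylphenyl)propanoate (racemic)
Conditions: LiHMDS (2.2 equiv), Pd(OAc)2 (3 mol %), DavePhos (6 mol %), toluene, rt → 80 °C
Reagents that add atoms: none
Why: Palladium-catalysed α-arylation of an ester enolate (oxidative addition of 1, transmetalation with the lithium enolate of 2, reductive elimination from a bulky electron-rich phosphine complex) should give the mono-arylated ester; the tert-butyl group suppresses Claisen condensation, and the racemic centre is erased in step 3.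

Step 2
Reactants: 3 tert-butyl 2-(2-methoxy-4-methylphenyl)propanoate
Product: 4 2-(2-methoxy-4-methylphenyl)propanoic acid (racemic)
Conditions: TFA, CH2Cl2, 0 °C → rt
Reagents that add atoms: none
Why: Acidolysis of the tert-butyl ester (E1 loss of isobutene) frees the acid without touching the aryl methyl ether.

Step 3
Reactants: 4 2-(2-methoxy-4-methylphenyl)propanoic acid; 5 3-bromo-1-(trimethylsilyl)prop-1-yne
Product: 7 (S)-2-(2-methoxy-4-methylphenyl)-2-methyl-5-(trimethylsilyl)pent-4-ynoic acid, via dilithium enediolate 6 (not isolated)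
Conditions: (R,R)-N,N'-bis[1-phenyl-2-(piperidin-1-yl)ethyl]propane-1,3-diamine (1.05 equiv), n-BuLi (4.1 equiv), THF, 0 °C; then 5 (1.5 equiv), −78 °C; 1 M HCl work-up (amine recovered from the aqueous phase)
Reagents that add atoms: none
Why: This is an enantioselective alkylation of a carboxylic acid enediolate held in a mixed aggregate with a C2-symmetric chiral dilithium amide (a non-covalent, recoverable auxiliary); enediolate 6 has no E/Z isomerism, so only face selection matters, the aggregate shields one face, the reactive propargylic bromide enters from the other to set the quaternary centre (future C2) as S, and the silyl cap removes the acidic alkyne C–H.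

Step 4
Reactants: 7 (S)-2-(2-methoxy-4-methylphenyl)-2-methyl-5-(trimethylsilyl)pent-4-ynoic acid
Product: 9 (S)-3-(2-methoxy-4-methylphenyl)-3-methyl-6-(trimethylsilyl)hex-5-yn-2-one, via dilithium gem-diolate 8 (not isolated)
Conditions: MeLi (3 equiv), Et2O, 0 °C → rt; inverse quench into cold 1 M HCl
Reagents that add atoms: methyllithium, [Li]C
Why: Addition of methyllithium to the lithium carboxylate stops at the stable dilithium gem-diolate 8, which collapses to the methyl ketone only on the acidic quench; the quaternary centre cannot epimerise.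

Step 5
Reactants: 9 (S)-3-(2-methoxy-4-methylphenyl)-3-methyl-6-(trimethylsilyl)hex-5-yn-2-one
Product: 10 trimethyl[(4R)-4-(2-methoxy-4-methylphenyl)-4,5-dimethylhex-5-en-1-yn-1-yl]silane
Conditions: Ph3PCH3Br (3 equiv), NaHMDS (2.8 equiv), THF, 0 → 60 °C
Reagents that add atoms: methyltriphenylphosphonium bromide, C[P+](c1ccccc1)(c1ccccc1)c1ccccc1.[Br-]
Why: Wittig methylenation with excess non-stabilised ylide turns the hindered methyl ketone into the isopropenyl group (future C1, its CH3 and C6); the silyl cap prevents deprotonation or alkyne–allene isomerisation, and the descriptor changes to R only through CIP priorities.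

Step 6
Reactants: 10 trimethyl[(4R)-4-(2-methoxy-4-methylphenyl)-4,5-dimethylhex-5-en-1-yn-1-yl]silane
Product: 11 1-[(3R)-2,3-dimethylhex-1-en-5-yn-3-yl]-2-methoxy-4-methylbenzene
Conditions: K2CO3 (0.5 equiv), MeOH, rt
Reagents that add atoms: none
Why: Methoxide-catalysed protodesilylation of the alkynylsilane removes the temporary cap under conditions that leave the alkene, ether and quaternary centre untouched.

Step 7
Reactants: 11 1-[(3R)-2,3-dimethylhex-1-en-5-yn-3-yl]-2-methoxy-4-methylbenzene
Product: 13 (1S,4R,5S)-4-(2-methoxy-4-methylphenyl)-4,5-dimethylbicyclo[3.1.0]hex-2-ene (aryl syn to the cyclopropane CH2), via cyclopropyl gold carbene 12 (not isolated)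
Conditions: Ph3PAuNTf2 (2 mol %), CH2Cl2 (0.05 M), 0 °C → rt; Et3N quench
Reagents that add atoms: none
Why: π-Acidic Ph3PAu+ binds the terminal alkyne and the isopropenyl group attacks it anti to gold with its CH2 terminus leading (Markovnikov, tertiary cation character at the methyl-bearing carbon), whereupon the vinyl-gold carbon closes onto that carbon across the incipient six-membered array to forge the C1–C5 fusion bond and give cyclopropyl gold carbene 12, which after a 1,2-hydride shift from the propargylic C3H2 and loss of Ph3PAu+ leaves the C3=C4 alkene of 13. The closest known reaction type is the gold(I)- or platinum(II)-catalysed cycloisomerisation of 1,5-enynes to bicyclo[3.1.0]hex-2-enes, which is established for terminal alkynes, for 1,1-disubstituted alkenes and for products carrying quaternary carbons. The cyclopentene closes 5-endo-dig at the alkyne (5-exo-trig at the alkene) and the cyclopropane closes 3-exo, so the net event is an intramolecular cyclopropanation of the alkene by the alkyne terminus acting as a carbene equivalent. C1 and C5 are necessarily cis because one alkyne carbon bridges both alkene carbons on one face, and their sense relative to C2 is set by the existing quaternary centre: in the reactive rotamer the propargyl arm stands perpendicular to the alkene plane, so one remaining C2 substituent lies beside =CH2 and the other is nearly eclipsed with the vinylic CH3 (A1,2 strain), and the bulky o-anisyl group should take the =CH2 side, which places it syn to the new cyclopropane CH2 (pseudo-equatorial on the boat-like bicycle) as the target requires. The step needs attack by the alkene rather than by the arene or oxygen, and hydride shift rather than proton loss or aryl migration: the only free ortho position is meta to both OCH3 and CH3, the phenol is capped as its methyl ether and paired with a non-nucleophilic counter-ion, the propargylic CH2 supplies the migrating hydrogen, and a donor phosphine favours carbene-like over open-cation behaviour.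

Step 8
Reactants: 13 (1S,4R,5S)-4-(2-methoxy-4-methylphenyl)-4,5-dimethylbicyclo[3.1.0]hex-2-ene
Product: 14 (1S,2R,5R)-2-(2-methoxy-4-methylphenyl)-1,2-dimethylbicyclo[3.1.0]hexane
Conditions: 2-nitrobenzenesulfonylhydrazide (6 equiv, in portions), Et3N, CH2Cl2, rt
Reagents that add atoms: none
Why: Diimide reduction transfers H2 in a concerted syn fashion to the strained cis-disubstituted cyclopentene and avoids the vinylcyclopropane hydrogenolysis that heterogeneous catalysts can cause; no stereocentre is made or disturbed.

Step 9
Reactants: 14 (1S,2R,5R)-2-(2-methoxy-4-methylphenyl)-1,2-dimethylbicyclo[3.1.0]hexane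
Product: 15 2-[(1S,2R,5R)-1,2-dimethylbicyclo[3.1.0]hexan-2-yl]-5-methylphenol (debromolaurinterol)
Conditions: NaSEt (6 equiv), DMF, 130 °C; cold 0.5 M HCl to pH 6–7
Reagents that add atoms: none
Why: SN2 dealkylation of the aryl methyl ether by thiolate at the methyl carbon works under basic conditions; it is chosen because Lewis or Brønsted acids would open the cyclopropane with participation of the liberated phenol.

Step 10
Reactants: 15 2-[(1S,2R,5R)-1,2-dimethylbicyclo[3.1.0]hexan-2-yl]-5-methylphenol
Product: 16 2,4-dibromo-6-[(1S,2R,5R)-1,2-dimethylbicyclo[3.1.0]hexan-2-yl]-3-methylphenol (target)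
Conditions: NBS (2.1 equiv), NaHCO3 (solid), MeCN, −20 → 0 °C, dark
Reagents that add atoms: N-bromosuccinimide, O=C1CCC(=O)N1Br
Why: Electrophilic aromatic bromination is steered by the free OH to its only open ortho and para positions (the remaining ring C–H is meta to OH), and NBS takes up the displaced proton as succinimide, so no HBr arises to open the cyclopropane.

## Compound list

1 | 2-bromo-5-methylanisole | COc1cc(C)ccc1Br | starting material
2 | tert-butyl propionate | CCC(=O)OC(C)(C)C | starting material
3 | tert-butyl 2-(2-methoxy-4-methylphenyl)propanoate (racemic) | Cc1ccc(C(C)C(=O)OC(C)(C)C)c(OC)c1 | intermediate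
4 | 2-(2-methoxy-4-methylphenyl)propanoic acid (racemic) | Cc1ccc(C(C)C(=O)O)c(OC)c1 | intermediate
5 | 3-bromo-1-(trimethylsilyl)prop-1-yne | C[Si](C)(C)C#CCBr | starting material
6 | dilithium enediolate of 4 (not isolated) | Cc1ccc(C(C)=C([O-])[O-])c(OC)c1.[Li+].[Li+] | intermediate
7 | (S)-2-(2-methoxy-4-methylphenyl)-2-methyl-5-(trimethylsilyl)pent-4-ynoic acid | Cc1ccc([C@](C(=O)O)(C)CC#C[Si](C)(C)C)c(OC)c1 | intermediate
8 | dilithium gem-diolate from 7 and MeLi (not isolated) | Cc1ccc([C@](C(C)([O-])[O-])(C)CC#C[Si](C)(C)C)c(OC)c1.[Li+].[Li+] | intermediate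
9 | (S)-3-(2-methoxy-4-methylphenyl)-3-methyl-6-(trimethylsilyl)hex-5-yn-2-one | Cc1ccc([C@](C(C)=O)(C)CC#C[Si](C)(C)C)c(OC)c1 | intermediate
10 | trimethyl[(4R)-4-(2-methoxy-4-methylphenyl)-4,5-dimethylhex-5-en-1-yn-1-yl]silane | Cc1ccc([C@](C(C)=C)(C)CC#C[Si](C)(C)C)c(OC)c1 | intermediate
11 | 1-[(3R)-2,3-dimethylhex-1-en-5-yn-3-yl]-2-methoxy-4-methylbenzene | Cc1ccc([C@](C(C)=C)(C)CC#C)c(OC)c1 | intermediate
12 | cyclopropyl gold(I) carbene: Ph3PAu carbene at C4 of the bicyclo[3.1.0]hexane, configuration as in 13, NTf2 salt (not isolated) | Cc1ccc([C@]2(C)CC(=[Au][P+](c4ccccc4)(c4ccccc4)c4ccccc4)[C@@H]3C[C@@]32C)c(OC)c1.O=S(=O)([N-]S(=O)(=O)C(F)(F)F)C(F)(F)F | intermediate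
13 | (1S,4R,5S)-4-(2-methoxy-4-methylphenyl)-4,5-dimethylbicyclo[3.1.0]hex-2-ene | Cc1ccc([C@]2(C)C=C[C@@H]3C[C@@]32C)c(OC)c1 | intermediate
14 | (1S,2R,5R)-2-(2-methoxy-4-methylphenyl)-1,2-dimethylbicyclo[3.1.0]hexane | Cc1ccc([C@]2(C)CC[C@@H]3C[C@@]32C)c(OC)c1 | intermediate
15 | 2-[(1S,2R,5R)-1,2-dimethylbicyclo[3.1.0]hexan-2-yl]-5-methylphenol | Cc1ccc([C@]2(C)CC[C@@H]3C[C@@]32C)c(O)c1 | intermediate
16 | 2,4-dibromo-6-[(1S,2R,5R)-1,2-dimethylbicyclo[3.1.0]hexan-2-yl]-3-methylphenol | Cc1c(Br)cc([C@]2(C)CC[C@@H]3C[C@@]32C)c(O)c1Br | target

Total step count: 10. Longest linear sequence: 10 steps (from 1).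

## Steps most likely to fail

**Step 7.** Possible failures:
- Facial selectivity at the isopropenyl group may be poor.
- The cationic intermediate may be diverted by proton loss to cyclohexadienes, by migration of the electron-rich aryl group, or by capture at the ether oxygen.

Fallback, from 9 back to 15: the same two carbons are joined as an alkene, and the CH2 is then delivered under direction by the phenol.
- K2CO3/MeOH removes silicon from 9 to give (S)-3-(2-methoxy-4-methylphenyl)-3-methylhex-5-yn-2-one F1.
- Anti-Markovnikov hydration of the alkyne (Cy2BH, then NaBO3) gives (S)-4-(2-methoxy-4-methylphenyl)-4-methyl-5-oxohexanal F2.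
- Intramolecular McMurry coupling (TiCl3, Zn–Cu, DME, reflux) gives 1-[(1R)-1,2-dimethylcyclopent-2-en-1-yl]-2-methoxy-4-methylbenzene F3.
- NaSEt in DMF gives 2-[(1R)-1,2-dimethylcyclopent-2-en-1-yl]-5-methylphenol F4.
- A Simmons–Smith cyclopropanation (Et2Zn, CH2I2, CH2Cl2), directed by the zinc phenoxide to the alkene face syn to the aryl group, gives 15.

**Step 3.** Possible failures:
- Face discrimination may be insufficient, because the ortho-methoxy group and the α-methyl group can disturb the mixed aggregate.
- The hindered enediolate may not convert fully.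

Fallback, from 4 back to 7: racemic alkylation followed by classical resolution.
- The dianion of 4 (LDA, 2.2 equiv, THF) is alkylated with 5 to give racemic 2-(2-methoxy-4-methylphenyl)-2-methyl-5-(trimethylsilyl)pent-4-ynoic acid F5.
- Fractional crystallisation with 1-phenylethylamine follows. The antipode is chosen so that the salt of the (S)-acid is the less soluble one. This gives the 1-phenylethylammonium salt of the (S)-acid F6.
- Acidification of F6 returns 7.

**Step 10.** Possible failures:
- The cyclopropane may open under electrophilic or adventitious acidic conditions, with capture by the neighbouring phenol oxygen.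
- The second bromination, at the hindered site between OH and CH3, may stall.
- Over-oxidation to bromodienones may occur.

Fallback, from 14 back to 16: both halogens are placed on the ether, so that a free phenol never meets an electrophilic bromine source.
- Directed ortho-lithiation of 14 (n-BuLi, TMEDA, Et2O) and a quench with 1,2-dibromotetrafluoroethane give (1S,2R,5R)-2-(3-bromo-2-methoxy-4-methylphenyl)-1,2-dimethylbicyclo[3.1.0]hexane F7.
- Para-bromination with NBS in MeCN gives (1S,2R,5R)-2-(3,5-dibromo-2-methoxy-4-methylphenyl)-1,2-dimethylbicyclo[3.1.0]hexane F8.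
- The di-ortho-flanked, more labile methyl ether of F8 is cleaved with NaSEt in DMF at about 90 °C to give 16.

## Further compounds

F1 | step 7 | (S)-3-(2-methoxy-4-methylphenyl)-3-methylhex-5-yn-2-one | Cc1ccc([C@](C(C)=O)(C)CC#C)c(OC)c1
F2 | step 7 | (S)-4-(2-methoxy-4-methylphenyl)-4-methyl-5-oxohexanal | Cc1ccc([C@](C(C)=O)(C)CCC=O)c(OC)c1
F3 | step 7 | 1-[(1R)-1,2-dimethylcyclopent-2-en-1-yl]-2-methoxy-4-methylbenzene | Cc1ccc([C@]2(C)CCC=C2C)c(OC)c1
F4 | step 7 | 2-[(1R)-1,2-dimethylcyclopent-2-en-1-yl]-5-methylphenol | Cc1ccc([C@]2(C)CCC=C2C)c(O)c1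
F5 | step 3 | racemic 2-(2-methoxy-4-methylphenyl)-2-methyl-5-(trimethylsilyl)pent-4-ynoic acid | Cc1ccc(C(C)(CC#C[Si](C)(C)C)C(=O)O)c(OC)c1
F6 | step 3 | 1-phenylethylammonium (S)-2-(2-methoxy-4-methylphenyl)-2-methyl-5-(trimethylsilyl)pent-4-ynoate (cation drawn without its configuration) | Cc1ccc([C@](C(=O)[O-])(C)CC#C[Si](C)(C)C)c(OC)c1.CC([NH3+])c1ccccc1
F7 | step 10 | (1S,2R,5R)-2-(3-bromo-2-methoxy-4-methylphenyl)-1,2-dimethylbicyclo[3.1.0]hexane | Cc1ccc([C@]2(C)CC[C@@H]3C[C@@]32C)c(OC)c1Br
F8 | step 10 | (1S,2R,5R)-2-(3,5-dibromo-2-methoxy-4-methylphenyl)-1,2-dimethylbicyclo[3.1.0]hexane | Cc1c(Br)cc([C@]2(C)CC[C@@H]3C[C@@]32C)c(OC)c1Br
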